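**Plan**

- Enabling feature: in ring B the C19–C20 ethylene next to C2 carries no substituent, so C20 can be inserted last into the C2–C19 bond of a seven-membered C2 ketone. The carbonyl that remains then delivers the C1 methyl and the C2=C3 olefin.
- Retrosynthesis: C1–C2 (methyl coupling on the C2=C3 enol triflate), then C2–C20 and C19–C20 (removal of C20), then C7–C8 (alkenyl triflate plus aldehyde), then C2–C3 (enolate acylation). This leaves a ring A cyclopentanone and a ring C/D decalin carrying the C19–C2 acid and the quaternary C9.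
- Forward: rings C and D arise first (asymmetric Robinson annulation) and receive C19/C2, C8 and the C9 methyl. Ring A (a chiral cyclopentenone) is joined by acylation, and the seven-membered ring is closed by a Nozaki–Hiyama–Kishi reaction. Ring B then reaches eight members by ring expansion; olefin installation and desilylation finish the route.
- Stereochemistry: C12 comes from a chiral-amine Michael addition. C17, C18 and C9 follow from substrate control on the trans-decalin. C5 comes from the cyclopentenone and C6 from anti alkylation beside it. C8 is set in the chromium-mediated closure and C7 by hydroxyl-directed hydrogenation. Ring B fixes the C2=C3 geometry.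

Key step: step 19

Remark: locants C1–C20 follow the carbon chain of the target (C1 = methyl on C2; ring A = C3–C7; ring B = C2, C3, C7, C8, C9, C18, C19, C20; ring C = C9–C12, C17, C18; ring D = C12–C17) and are used for all intermediates; β is the face of the C12 methyl and α the opposite face; the sense of induction in step 2 is assumed to follow the behaviour of simple 2-methylcyclohexanone imines.

**Route**

Step 1
Reactants: 1 3,3-dimethylcyclohexanone
Product: 3 2,5,5-trimethylcyclohexanone (racemic), via lithium enolate 2 (not isolated)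
Conditions: LiN(iPr)2, THF, −78 °C; MeI, −78 → 0 °C
Reagents that add atoms: iodomethane, CI
Why: Kinetic enolate alkylation, in which the amide base removes a proton from the methylene remote from the gem-dimethyl carbon (the other α-methylene is neopentyl-shielded) and the enolate is methylated once; the new C–H stereocentre is racemic and is erased in step 2.

Step 2
Reactants: 3 2,5,5-trimethylcyclohexanone (racemic); 4 but-3-en-2-one
Product: 7 (S)-2,5,5-trimethyl-2-(3-oxobutyl)cyclohexanone, via imine 5 (not isolated), via Michael adduct imine 6 (not isolated)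
Conditions: (R)-1-phenylethylamine, TsOH (cat.), toluene, reflux, −H2O; 4, THF, 25 → 40 °C; aq. AcOH, 25 °C
Reagents that add atoms: none
Why: Asymmetric Michael addition of a chiral imine through its more substituted secondary enamine tautomer (first half of an asymmetric Robinson annulation), in which the aza-ene-like transition state should add the enone to the enamine face away from the phenyl group and so set the quaternary C12 as (S).

Step 3
Reactants: 7 (S)-2,5,5-trimethyl-2-(3-oxobutyl)cyclohexanone
Product: 8 (S)-4a,7,7-trimethyl-4,4a,5,6,7,8-hexahydronaphthalen-2(3H)-one (C9 ketone; C17=C18)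
Conditions: NaOMe, MeOH, 60 °C
Reagents that add atoms: none
Why: Intramolecular aldol condensation (second half of the Robinson annulation), in which the methyl ketone enolate closes ring C onto the ring carbonyl and water is lost to the conjugated octalone without touching C12.

Step 4
Reactants: 8 (S)-4a,7,7-trimethyl-4,4a,5,6,7,8-hexahydronaphthalen-2(3H)-one
Product: 10 trans-decalone tert-butyl ester (9-oxo; 12β-Me; 17α-H; 18α-CH2CO2tBu), via lithium enolate 9 (not isolated)
Conditions: Li, NH3(l), THF, tBuOH (1 equiv), −78 °C; isoprene; −NH3; BrCH2CO2tBu, THF, −78 → 0 °C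
Reagents that add atoms: tert-butyl bromoacetate, CC(C)(C)OC(=O)CBr
Why: Birch-type reductive alkylation of an enone, in which protonation at C17 gives the trans ring fusion (H opposite the angular methyl) and the regiodefined C9–C18 enolate is alkylated at C18 from the α face, because β (axial) attack would be 1,3-diaxial to the C12 methyl, so the acetate chain ends equatorial.

Step 5
Reactants: 10 trans-decalone tert-butyl ester
Product: 12 Δ9(10)-enol triflate of 10, via potassium enolate 11 (not isolated)
Conditions: KN(SiMe3)2, THF, −78 °C; PhNTf2, −78 → 0 °C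
Reagents that add atoms: N-phenylbis(trifluoromethanesulfonimide), O=S(=O)(N(c1ccccc1)S(=O)(=O)C(F)(F)F)C(F)(F)F
Why: Kinetic enolate O-sulfonylation, in which the hindered base removes a C10 methylene proton in preference to the tertiary C18–H and the less acidic ester α-protons, and the enolate is trapped as the enol triflate.

Step 6
Reactants: 12 Δ9(10)-enol triflate of 10
Product: 13 allylic alcohol (C9–CH2OH on the Δ9(10) olefin)
Conditions: Bu3SnCH2OH, Pd(PPh3)4 (cat.), LiCl, 1,4-dioxane, 100 °C
Reagents that add atoms: (tributylstannyl)methanol, CCCC[Sn](CCCC)(CCCC)CO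
Why: Stille cross-coupling of an alkenyl triflate with chloride-assisted transfer of the hydroxymethyl group from tin, which installs C8 on C9 at the alcohol oxidation level.

Step 7
Reactants: 13 allylic alcohol
Product: 14 9α,10α-methano alcohol (cyclopropane; 9β-CH2OH)
Conditions: Et2Zn, CH2I2, CH2Cl2, 0 → 25 °C
Reagents that add atoms: diiodomethane, ICI
Why: Simmons–Smith cyclopropanation accelerated by the allylic hydroxyl, in which the zinc carbenoid adds to the α face of the olefin, opposite the axial C12 methyl (the usual outcome for such olefins in trans-fused angular-methyl decalins), so the new methylene is α on C9 and C8 stays β.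

Step 8
Reactants: 14 9α,10α-methano alcohol
Product: 15 hydroxy ester (9α-Me; 9β-CH2OH; 18α-CH2CO2tBu)
Conditions: H2 (3 atm), PtO2, AcOH, 25 °C
Reagents that add atoms: none
Why: Catalytic hydrogenolysis of a cyclopropane at its least substituted bond (C10–CH2), which converts the α methylene into the axial C9 methyl with retention at C9 because no bond to C9 is broken.

Step 9
Reactants: 15 hydroxy ester
Product: 17 decalin acetic acid (C2 acid; 9β-CH2OSiEt3; 9α-Me), via bis-silyl derivative 16 (not isolated)
Conditions: Et3SiOTf, 2,6-lutidine, CH2Cl2, 0 → 25 °C; K2CO3, MeOH–H2O, 0 °C; pH 5 work-up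
Reagents that add atoms: triethylsilyl trifluoromethanesulfonate, CC[Si](CC)(CC)OS(=O)(=O)C(F)(F)F
Why: Silyl triflate-mediated O-silylation combined with tert-butyl ester cleavage (silylation of the ester carbonyl and loss of isobutene), after which mild aqueous base hydrolyses only the labile silyl ester and leaves the neopentyl triethylsilyl ether on O8.

Step 10
Reactants: 18 (S)-4-(tert-butyldimethylsilyloxy)cyclopent-2-enone
Product: 20 (4R,5S)-4-(tert-butyldimethylsilyloxy)-5-methylcyclopent-2-enone, via lithium dienolate 19 (not isolated)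
Conditions: LiN(iPr)2, THF, −78 °C; MeI, −78 → −40 °C
Reagents that add atoms: iodomethane, CI
Why: Kinetic α′-alkylation of a cross-conjugated enone enolate, in which loss of the neighbouring silyloxy group would require an antiaromatic cyclopentadienone and should not compete at low temperature, and iodomethane enters anti to that silyloxy group to give the trans C5/C6 relationship.

Step 11
Reactants: 20 (4R,5S)-4-(tert-butyldimethylsilyloxy)-5-methylcyclopent-2-enone
Product: 21 (2S,3R)-3-(tert-butyldimethylsilyloxy)-2-methylcyclopentanone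
Conditions: H2 (1 atm), Pd/C, EtOAc, 25 °C
Reagents that add atoms: none
Why: Heterogeneous catalytic hydrogenation of the enone C=C under neutral conditions, which leaves both stereocentres and the silyl ether in place and gives the thermodynamically preferred trans ketone.

Step 12
Reactants: 17 decalin acetic acid; 21 (2S,3R)-3-(tert-butyldimethylsilyloxy)-2-methylcyclopentanone
Product: 24 1,3-diketone (C2–C3 joined; enolised in solution), via acid chloride 22 (not isolated), via lithium enolate 23 (not isolated)
Conditions: 17, 1-chloro-N,N,2-trimethylprop-1-en-1-amine, CH2Cl2, 0 → 25 °C; 21 (2.2 equiv), LiN(iPr)2 (2.2 equiv), THF, −78 °C; then 22, −78 → −40 °C; aq. NH4Cl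
Reagents that add atoms: none
Why: Claisen-type C-acylation of a kinetic lithium enolate with an acid chloride, in which the base deprotonates the unhindered C3 methylene instead of the tertiary C6–H (so the β-silyloxy group is not eliminated) and the second equivalent of enolate takes up the acidic proton of the diketone.

Step 13
Reactants: 24 1,3-diketone
Product: 25 vinylogous triflate (C7–OTf; C7=C3; C2 ketone)
Conditions: Tf2O, iPr2NEt, CH2Cl2, −78 °C
Reagents that add atoms: trifluoromethanesulfonic anhydride, O=S(=O)(OS(=O)(=O)C(F)(F)F)C(F)(F)F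
Why: Enol O-triflation of a 1,3-diketone, in which, as with other 2-acylcycloalkanones, the ring oxygen should be sulfonylated to give the endocyclic β-triflyloxy enone (less allylic strain than the exocyclic isomer) and so activate C7.

Step 14
Reactants: 25 vinylogous triflate
Product: 26 primary alcohol (C8–OH) of 25
Conditions: HF·pyridine, pyridine, THF, 0 °C
Reagents that add atoms: none
Why: Selective desilylation, in which buffered fluoride cleaves the primary triethylsilyl ether much faster than the secondary tert-butyldimethylsilyl ether and should spare the vinylogous triflate.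

Step 15
Reactants: 26 primary alcohol
Product: 27 aldehyde (C8=O) triflate
Conditions: Dess–Martin periodinane, NaHCO3, CH2Cl2, 0 → 25 °C
Reagents that add atoms: none
Why: Dess–Martin oxidation of the neopentyl alcohol to the non-enolisable C8 aldehyde under buffered conditions that leave the triflate, the ketone and the silyl ether alone.

Step 16
Reactants: 27 aldehyde triflate
Product: 28 five–seven–six–six γ-hydroxy enone (8β-OH; C7=C3; C2 ketone)
Conditions: CrCl2 (excess), NiCl2 (cat.), degassed DMF, high dilution, 25 → 50 °C
Reagents that add atoms: none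
Why: Intramolecular Nozaki–Hiyama–Kishi reaction, in which zerovalent nickel inserts into the C7–OTf bond, transmetallation gives a trivalent alkenylchromium species that adds only to the aldehyde to close the seven-membered ring, and the aldehyde is expected to react through the rotamer whose oxygen and chromium are turned away from the axial C9 methyl, which gives the 8β alcohol.

Step 17
Reactants: 28 γ-hydroxy enone
Product: 29 saturated hydroxy ketone (3β-H; 7β-H; 8β-OH)
Conditions: H2, [Ir(cod)(PCy3)(py)]PF6 (cat.), CH2Cl2, 25 °C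
Reagents that add atoms: none
Why: Hydroxyl-directed homogeneous hydrogenation, in which the cationic iridium catalyst binds the C8 hydroxyl and delivers both hydrogens to the β face of the tetrasubstituted olefin, which is also the face opposite the C6 methyl, so C7–H becomes β and the 5–7 ring fusion cis.

Step 18
Reactants: 29 saturated hydroxy ketone
Product: 30 bis-silyl five–seven–six–six C2 ketone
Conditions: tBuMe2SiOTf, 2,6-lutidine, CH2Cl2, −78 → 0 °C
Reagents that add atoms: tert-butyldimethylsilyl trifluoromethanesulfonate, CC(C)(C)[Si](C)(C)OS(=O)(=O)C(F)(F)F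
Why: Silylation of the hindered secondary C8 alcohol with a silyl triflate and a weak hindered base that should neither enolise the ketone nor epimerise C3.

Step 19
Reactants: 30 bis-silyl five–seven–six–six C2 ketone
Product: 32 five–eight–six–six C2 ketone (bis-silyl ether), via α-silyl ketone 31 (not isolated)
Conditions: AlMe3, Me3SiCHN2, CH2Cl2, −78 → −20 °C; 1 M HCl, THF, 0 °C
Reagents that add atoms: trimethylsilyldiazomethane, C[Si](C)(C)C=[N+]=[N-]
Why: This is a Lewis acid-promoted diazoalkane homologation of a cyclic ketone (Tiffeneau–Demjanov-type): AlMe3 activates the C2 carbonyl, the diazo carbon adds to C2, and loss of N2 drives a 1,2-shift of the C19 methylene that forms the C2–C20 and C19–C20 bonds. Ring B is therefore formed by one-carbon enlargement of the seven-membered ring and not by a direct eight-membered cyclisation, which avoids the entropic and transannular cost of medium-ring closure. The first product is the α-silyl ketone 31 with silicon on C20, which is too hindered to insert a second time and is protodesilylated by dilute acid to 32. No stereocentre is created, and C3, C7 and C8 should stay untouched because the promoter is not basic. The step needs migration of C19 and not of the ring-fusion carbon C3; the bulky silyldiazomethane–aluminium adduct favours shift of the less substituted α-carbon, and C3 is tertiary and flanked by the substituted C7. Both oxygens are silylated so that no free hydroxyl competes for the aluminium reagent.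

Step 20
Reactants: 32 five–eight–six–six C2 ketone
Product: 33 C2=C3 enol triflate
Conditions: Tf2O, 2,6-di-tert-butyl-4-methylpyridine, CH2Cl2, 0 → 25 °C
Reagents that add atoms: trifluoromethanesulfonic anhydride, O=S(=O)(OS(=O)(=O)C(F)(F)F)C(F)(F)F
Why: Thermodynamic enol triflate formation, in which O-triflation of the ketone followed by proton loss under product-stability control should give the more substituted C2=C3 isomer (tetrasubstituted and exocyclic to ring A), with its geometry fixed by the eight-membered ring.

Step 21
Reactants: 33 C2=C3 enol triflate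
Product: 34 bis(tert-butyldimethylsilyl) ether of the target
Conditions: MeMgBr, Fe(acac)3 (cat.), THF–NMP, −30 → 0 °C
Reagents that add atoms: methylmagnesium bromide, C[Mg]Br
Why: Iron-catalysed Kumada-type cross-coupling of an alkenyl triflate with a Grignard reagent, in which a low-valent iron species transfers the methyl group (which has no β-hydrogen) to C2 with retention of the ring-defined olefin geometry.

Step 22
Reactants: 34 bis(tert-butyldimethylsilyl) ether of the target
Product: 35 target diol CNP0213887.1
Conditions: Bu4NF, THF, 50 °C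
Reagents that add atoms: none
Why: Fluoride-mediated cleavage of both silyl ethers through Si–F bond formation under non-acidic conditions that should not move the tetrasubstituted olefin.

**Compound list**

1 | 3,3-dimethylcyclohexanone | CC1(C)CCCC(=O)C1 | starting material
2 | lithium 5,5-dimethylcyclohex-1-enolate (formed in situ) | [Li]OC1=CCCC(C)(C)C1 | intermediate
3 | 2,5,5-trimethylcyclohexanone (racemic) | CC1CCC(C)(C)CC1=O | intermediate
4 | but-3-en-2-one | CC(=O)C=C | starting material
5 | N-[(R)-1-phenylethyl] imine of 3 (formed in situ) | CC1CCC(C)(C)CC1=N[C@H](C)c1ccccc1 | intermediate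
6 | N-[(R)-1-phenylethyl] imine of diketone 7 (Michael adduct; formed in situ) | CC(=O)CC[C@]1(C)CCC(C)(C)CC1=N[C@H](C)c1ccccc1 | intermediate
7 | (S)-2,5,5-trimethyl-2-(3-oxobutyl)cyclohexanone | CC(=O)CC[C@]1(C)CCC(C)(C)CC1=O | intermediate
8 | (S)-4a,7,7-trimethyl-4,4a,5,6,7,8-hexahydronaphthalen-2(3H)-one (C9 ketone; C17=C18) | O=C1C=C2CC(C)(C)CC[C@@]2(C)CC1 | intermediate
9 | lithium C9(O)=C18 enolate of the trans-decalone (17α-H; formed in situ) | [Li]OC1=C[C@@H]2CC(C)(C)CC[C@@]2(C)CC1 | intermediate
10 | trans-decalone tert-butyl ester (9-oxo; 12β-Me; 17α-H; 18α-CH2CO2tBu) | CC(C)(C)OC(=O)C[C@H]1[C@@H]2CC(C)(C)CC[C@@]2(C)CCC1=O | intermediate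
11 | potassium Δ9(10)-enolate of 10 (formed in situ) | CC(C)(C)OC(=O)C[C@H]1[C@@H]2CC(C)(C)CC[C@@]2(C)CC=C1O[K] | intermediate
12 | Δ9(10)-enol triflate of 10 | CC(C)(C)OC(=O)C[C@H]1[C@@H]2CC(C)(C)CC[C@@]2(C)CC=C1OS(=O)(=O)C(F)(F)F | intermediate
13 | allylic alcohol (C9–CH2OH on the Δ9(10) olefin) | CC(C)(C)OC(=O)C[C@H]1[C@@H]2CC(C)(C)CC[C@@]2(C)CC=C1CO | intermediate
14 | 9α,10α-methano alcohol (cyclopropane; 9β-CH2OH) | CC(C)(C)OC(=O)C[C@H]1[C@@H]2CC(C)(C)CC[C@@]2(C)C[C@H]3C[C@@]13CO | intermediate
15 | hydroxy ester (9α-Me; 9β-CH2OH; 18α-CH2CO2tBu) | CC(C)(C)OC(=O)C[C@H]1[C@@H]2CC(C)(C)CC[C@@]2(C)CC[C@]1(C)CO | intermediate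
16 | triethylsilyl ester and triethylsilyl ether of the hydroxy acid (formed in situ) | CC[Si](CC)(CC)OC(=O)C[C@H]1[C@@H]2CC(C)(C)CC[C@@]2(C)CC[C@]1(C)CO[Si](CC)(CC)CC | intermediate
17 | decalin acetic acid (C2 acid; 9β-CH2OSiEt3; 9α-Me) | OC(=O)C[C@H]1[C@@H]2CC(C)(C)CC[C@@]2(C)CC[C@]1(C)CO[Si](CC)(CC)CC | intermediate
18 | (S)-4-(tert-butyldimethylsilyloxy)cyclopent-2-enone | O=C1C=C[C@@H](O[Si](C)(C)C(C)(C)C)C1 | starting material
19 | lithium cross-conjugated dienolate of 18 (formed in situ) | [Li]OC1=C[C@H](O[Si](C)(C)C(C)(C)C)C=C1 | intermediate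
20 | (4R,5S)-4-(tert-butyldimethylsilyloxy)-5-methylcyclopent-2-enone | O=C1C=C[C@@H](O[Si](C)(C)C(C)(C)C)[C@@H]1C | intermediate
21 | (2S,3R)-3-(tert-butyldimethylsilyloxy)-2-methylcyclopentanone | O=C1CC[C@@H](O[Si](C)(C)C(C)(C)C)[C@@H]1C | intermediate
22 | acid chloride of 17 (formed in situ) | O=C(Cl)C[C@H]1[C@@H]2CC(C)(C)CC[C@@]2(C)CC[C@]1(C)CO[Si](CC)(CC)CC | intermediate
23 | lithium C7(O)=C3 enolate of 21 (formed in situ) | [Li]OC1=CC[C@@H](O[Si](C)(C)C(C)(C)C)[C@@H]1C | intermediate
24 | 1,3-diketone (C2–C3 joined; C3 not defined, enolised) | O=C1[C@@H](C)[C@H](O[Si](C)(C)C(C)(C)C)CC1C(=O)C[C@H]1[C@@H]2CC(C)(C)CC[C@@]2(C)CC[C@]1(C)CO[Si](CC)(CC)CC | intermediate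
25 | vinylogous triflate (C7–OTf; C7=C3; C2 ketone; C8–OSiEt3) | FC(F)(F)S(=O)(=O)OC1=C(C(=O)C[C@H]2[C@@H]3CC(C)(C)CC[C@@]3(C)CC[C@]2(C)CO[Si](CC)(CC)CC)C[C@@H](O[Si](C)(C)C(C)(C)C)[C@@H]1C | intermediate
26 | primary alcohol (C8–OH) of 25 | FC(F)(F)S(=O)(=O)OC1=C(C(=O)C[C@H]2[C@@H]3CC(C)(C)CC[C@@]3(C)CC[C@]2(C)CO)C[C@@H](O[Si](C)(C)C(C)(C)C)[C@@H]1C | intermediate
27 | aldehyde (C8=O) triflate | FC(F)(F)S(=O)(=O)OC1=C(C(=O)C[C@H]2[C@@H]3CC(C)(C)CC[C@@]3(C)CC[C@]2(C)C=O)C[C@@H](O[Si](C)(C)C(C)(C)C)[C@@H]1C | intermediate
28 | five–seven–six–six γ-hydroxy enone (8β-OH; C7=C3; C2 ketone; 5β-OSi) | O=C1C[C@H]2[C@@H]3CC(C)(C)CC[C@@]3(C)CC[C@]2(C)[C@H](O)C2=C1C[C@@H](O[Si](C)(C)C(C)(C)C)[C@@H]2C | intermediate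
29 | saturated hydroxy ketone (3β-H; 7β-H; 8β-OH) | O=C1C[C@H]2[C@@H]3CC(C)(C)CC[C@@]3(C)CC[C@]2(C)[C@H](O)[C@H]2[C@@H](C)[C@H](O[Si](C)(C)C(C)(C)C)C[C@@H]12 | intermediate
30 | bis-silyl five–seven–six–six C2 ketone | O=C1C[C@H]2[C@@H]3CC(C)(C)CC[C@@]3(C)CC[C@]2(C)[C@H](O[Si](C)(C)C(C)(C)C)[C@H]2[C@@H](C)[C@H](O[Si](C)(C)C(C)(C)C)C[C@@H]12 | intermediate
31 | C20-trimethylsilyl eight-membered ketone (C20 not defined; formed in situ) | O=C1C([Si](C)(C)C)C[C@H]2[C@@H]3CC(C)(C)CC[C@@]3(C)CC[C@]2(C)[C@H](O[Si](C)(C)C(C)(C)C)[C@H]2[C@@H](C)[C@H](O[Si](C)(C)C(C)(C)C)C[C@@H]12 | intermediate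
32 | five–eight–six–six C2 ketone (bis-silyl ether) | O=C1CC[C@H]2[C@@H]3CC(C)(C)CC[C@@]3(C)CC[C@]2(C)[C@H](O[Si](C)(C)C(C)(C)C)[C@H]2[C@@H](C)[C@H](O[Si](C)(C)C(C)(C)C)C[C@@H]12 | intermediate
33 | C2=C3 enol triflate | FC(F)(F)S(=O)(=O)O/C1=C2\C[C@@H](O[Si](C)(C)C(C)(C)C)[C@H](C)[C@@H]2[C@@H](O[Si](C)(C)C(C)(C)C)[C@@]2(C)CC[C@]3(C)CCC(C)(C)C[C@H]3[C@@H]2CC1 | intermediate
34 | bis(tert-butyldimethylsilyl) ether of the target | C/C1=C2\C[C@@H](O[Si](C)(C)C(C)(C)C)[C@H](C)[C@@H]2[C@@H](O[Si](C)(C)C(C)(C)C)[C@@]2(C)CC[C@]3(C)CCC(C)(C)C[C@H]3[C@@H]2CC1 | intermediate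
35 | target diol CNP0213887.1 | C/C1=C2\C[C@@H](O)[C@H](C)[C@@H]2[C@@H](O)[C@@]2(C)CC[C@]3(C)CCC(C)(C)C[C@H]3[C@@H]2CC1 | target

**Step count and risks**

Total: 22 steps. Longest linear sequence: 20 steps (steps 1–9, then 12–22); the ring A branch (steps 10–11) joins at step 12.

Steps most likely to fail:

1. Step 16. The closure onto the hindered neopentyl aldehyde may be slow, so that protonolysis of the alkenylchromium intermediate or intermolecular coupling takes over, and facial control at C8 may be incomplete. The fallback sets out from 27. Miyaura borylation (B2pin2, PdCl2(dppf), KOAc, 1,4-dioxane, 80 °C) should convert the triflate into the pinacol alkenylboronate aldehyde F1. Rhodium-catalysed intramolecular 1,2-addition of the boronate to the aldehyde ([Rh(cod)Cl]2, aq. KOH, 1,4-dioxane, 60 °C) would then form the same C7–C8 bond through a closed rhodium alkoxide transition state and return to the route at 28.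

2. Step 19. The ring-fusion carbon C3 may migrate in competition with C19, epoxide formation may intervene, or the hindered ketone may react incompletely. The fallback sets out from 30. Insertion of ethyl diazoacetate promoted by BF3·OEt2 (CH2Cl2, −78 → 0 °C) also shifts the less substituted carbon and cannot repeat itself, and should give the C20 ethoxycarbonyl eight-membered ketone F2. Krapcho dealkoxycarbonylation (LiCl, wet DMSO, 140 °C) would then return to the route at 32.

3. Step 20. Proton loss may occur toward C20 instead of C3, giving the regioisomeric enol triflate, and a silyl ether may be lost in the acidic medium. The fallback sets out from 32. Silyl enol ether formation under equilibrating conditions (Me3SiCl, NaI, Et3N, MeCN, 25 °C) should give mainly the C2=C3 trimethylsilyl enol ether F3, which can be freed of its regioisomer by chromatography. MeLi (THF, 0 °C) would release the regiodefined C2=C3 lithium enolate F4, and PhNTf2 would triflate it, returning to the route at 33.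

Further compounds
F1 | step 16 | pinacol alkenylboronate aldehyde (C7–B(pin) in place of C7–OTf of 27) | CC1(C)OB(OC1(C)C)C1=C(C(=O)C[C@H]2[C@@H]3CC(C)(C)CC[C@@]3(C)CC[C@]2(C)C=O)C[C@@H](O[Si](C)(C)C(C)(C)C)[C@@H]1C
F2 | step 19 | C20 ethoxycarbonyl eight-membered ketone (β-keto ester of 32) | O=C1C(C(=O)OCC)C[C@H]2[C@@H]3CC(C)(C)CC[C@@]3(C)CC[C@]2(C)[C@H](O[Si](C)(C)C(C)(C)C)[C@H]2[C@@H](C)[C@H](O[Si](C)(C)C(C)(C)C)C[C@@H]12
F3 | step 20 | C2=C3 trimethylsilyl enol ether of 32 | C[Si](C)(C)O/C1=C2\C[C@@H](O[Si](C)(C)C(C)(C)C)[C@H](C)[C@@H]2[C@@H](O[Si](C)(C)C(C)(C)C)[C@@]2(C)CC[C@]3(C)CCC(C)(C)C[C@H]3[C@@H]2CC1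
F4 | step 20 | C2=C3 lithium enolate of 32 | [Li]O/C1=C2\C[C@@H](O[Si](C)(C)C(C)(C)C)[C@H](C)[C@@H]2[C@@H](O[Si](C)(C)C(C)(C)C)[C@@]2(C)CC[C@]3(C)CCC(C)(C)C[C@H]3[C@@H]2CC1
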